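The route rests on reading the 8-hydroxy-2,2-dimethyl-2H-chromene of ring B (chromene numbering) as a rearranged ortho-quinol: its free C8 hydroxyl sits ortho to the ring oxygen at C8a, with C4 on the adjacent C4a. The key step oxidises a phenol carrying a (Z)-3-hydroxy-3-methylbutenyl chain to a spiro 2,5-dihydrofuran dienone, whose vinyl carbon then shifts from the spiro carbon (future C8a) to the neighbouring carbon (future C4a) under acid. This one operation installs the ring oxygen, enlarges the five-membered ether ring to the pyran and returns the dienone carbonyl as the C8 hydroxyl. Claisen condensation with a prenylated, MOM-protected phloroacetophenone and acid-mediated ring closure complete the flavone.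

Key step: step 5

Remark: compound 11 (and F7) is drawn as the 1,3-diketone although it should exist largely as enol and cyclic hemiketal tautomers; compound 9 is racemic at its spiro carbon, which is lost again in the same step.

Step 1
Reactants: 1 2,4,6-trihydroxyacetophenone; 2 prenyl bromide (1-bromo-3-methylbut-2-ene)
Product: 3 1-[2,4,6-trihydroxy-3-(3-methylbut-2-en-1-yl)phenyl]ethan-1-one
Conditions: 10% aq. KOH, 0 °C → rt
Reagents that add atoms: none
Why: C-prenylation of the ambident phloroacetophenone phenolate (electrophilic aromatic substitution through carbon) should be favoured in water, where the oxygen is solvated, and the two open ring positions are equivalent, so a single mono-C-prenyl compound is expected beside over-alkylated material.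

Step 2
Reactants: 3 1-[2,4,6-trihydroxy-3-(3-methylbut-2-en-1-yl)phenyl]ethan-1-one
Product: 4 1-[2-hydroxy-4,6-bis(methoxymethoxy)-3-(3-methylbut-2-en-1-yl)phenyl]ethan-1-one
Conditions: MOMCl (2.2 equiv), i-Pr2NEt, CH2Cl2, 0 °C → rt
Reagents that add atoms: chloromethyl methyl ether (MOMCl), COCCl
Why: Williamson-type O-alkylation with MOMCl should take the 4-hydroxyl and the less hindered of the two carbonyl-flanking hydroxyls, leaving the hydroxyl wedged between acetyl and prenyl hydrogen-bonded and free, which later fixes the prenyl group at C8.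

Step 3
Reactants: 5 methyl 3-hydroxy-4-iodobenzoate; 6 2-methylbut-3-yn-2-ol
Product: 7 methyl 3-hydroxy-4-(3-hydroxy-3-methylbut-1-yn-1-yl)benzoate
Conditions: PdCl2(PPh3)2 (cat.), CuI (cat.), Et3N, THF, rt
Reagents that add atoms: none
Why: Sonogashira coupling of the ester-activated aryl iodide should proceed at room temperature, where the ortho-alkynylphenol does not yet cycloisomerise to the benzofuran.

Step 4
Reactants: 7 methyl 3-hydroxy-4-(3-hydroxy-3-methylbut-1-yn-1-yl)benzoate
Product: 8 methyl 3-hydroxy-4-[(1Z)-3-hydroxy-3-methylbut-1-en-1-yl]benzoate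
Conditions: H2 (1 atm), Lindlar catalyst, quinoline, EtOAc, rt
Reagents that add atoms: none
Why: Lindlar semihydrogenation delivers both hydrogens to one face of the alkyne and so should set the Z double bond, with quinoline holding back over-reduction.

Step 5
Reactants: 8 methyl 3-hydroxy-4-[(1Z)-3-hydroxy-3-methylbut-1-en-1-yl]benzoate
Product: 10 methyl 8-hydroxy-2,2-dimethyl-2H-chromene-6-carboxylate, via spiro ortho-quinol ether 9 (not isolated)
Conditions: PhI(OAc)2 (1.0 equiv), CH2Cl2–(CF3)2CHOH 9:1, −40 °C; then CF3CO2H, −40 °C → rt
Reagents that add atoms: none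
Why: PhI(OAc)2 oxidises the phenol, and the tertiary hydroxyl, held beside the ring by the Z double bond, adds to the chain-bearing ortho carbon (5-exo-trig closure of the spiro 2,5-dihydrofuran, an oxidative dearomatising spiro-etherification) to give the ortho-quinol ether 9. Acid then protonates the dienone carbonyl and the vinyl carbon shifts from the spiro carbon to the neighbouring ring CH (dienone–phenol rearrangement), which enlarges the five-membered ether ring to the six-membered pyran, and loss of a proton restores the arene with the former carbonyl as the C8 hydroxyl. The closest known reactions are the hypervalent-iodine spirocyclisation of phenols bearing a pendant alcohol and the acid-promoted, ring-enlarging dienone–phenol rearrangement of spirocyclic cyclohexadienones. The spiro carbon is the only new stereocentre; it forms as a racemate and disappears on rearomatisation, so no control is needed. The step needs carbon, not oxygen, to migrate: the vinyl shift leaves an oxocarbenium ion stabilised by the ring oxygen, whereas an oxygen shift would leave only an allyl cation, and the only other neighbour of the spiro carbon is the carbonyl carbon. It also needs the oxidation to be complete before the acid arrives, so that the allylic alcohol is not closed onto the phenol oxygen and the product phenol never meets the oxidant; one equivalent of oxidant at −40 °C ahead of the acid should secure this.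

Step 6
Reactants: 4 1-[2-hydroxy-4,6-bis(methoxymethoxy)-3-(3-methylbut-2-en-1-yl)phenyl]ethan-1-one; 10 methyl 8-hydroxy-2,2-dimethyl-2H-chromene-6-carboxylate
Product: 11 1-[2-hydroxy-4,6-bis(methoxymethoxy)-3-(3-methylbut-2-en-1-yl)phenyl]-3-(8-hydroxy-2,2-dimethyl-2H-chromen-6-yl)propane-1,3-dione
Conditions: LiHMDS (5 equiv), THF, −78 °C → rt; aq. NH4Cl
Reagents that add atoms: none
Why: Crossed Claisen condensation: the lithium enolate of 4 (present as the phenolate dianion) should add to the methyl ester, which carries its phenol as the lithium phenolate as methyl salicylate does in related condensations, and the product is removed from the equilibrium as its diketonate.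

Step 7
Reactants: 11 1-[2-hydroxy-4,6-bis(methoxymethoxy)-3-(3-methylbut-2-en-1-yl)phenyl]-3-(8-hydroxy-2,2-dimethyl-2H-chromen-6-yl)propane-1,3-dione
Product: 13 5,7-dihydroxy-2-(8-hydroxy-2,2-dimethyl-2H-chromen-6-yl)-8-(3-methylbut-2-en-1-yl)-4H-chromen-4-one, via bis-MOM flavone 12 (not isolated)
Conditions: HCl (cat.), MeOH–THF, rt; then 3 M HCl, 50 °C
Reagents that add atoms: none
Why: Acid-catalysed cyclodehydration of the ortho-hydroxyaryl 1,3-diketone (the closing step of the Baker–Venkataraman flavone synthesis) should proceed through the only free ortho hydroxyl while both MOM groups are still in place, which puts the prenyl group at C8, and the stronger acid then removes the MOM groups by acetal exchange with methanol.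

Compound list
1 | 2,4,6-trihydroxyacetophenone | CC(=O)c1c(O)cc(O)cc1O | starting material
2 | prenyl bromide (1-bromo-3-methylbut-2-ene) | CC(C)=CCBr | starting material
3 | 1-[2,4,6-trihydroxy-3-(3-methylbut-2-en-1-yl)phenyl]ethan-1-one | CC(=O)c1c(O)cc(O)c(CC=C(C)C)c1O | intermediate
4 | 1-[2-hydroxy-4,6-bis(methoxymethoxy)-3-(3-methylbut-2-en-1-yl)phenyl]ethan-1-one | CC(=O)c1c(O)c(CC=C(C)C)c(OCOC)cc1OCOC | intermediate
5 | methyl 3-hydroxy-4-iodobenzoate | COC(=O)c1ccc(I)c(O)c1 | starting material
6 | 2-methylbut-3-yn-2-ol | CC(C)(O)C#C | starting material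
7 | methyl 3-hydroxy-4-(3-hydroxy-3-methylbut-1-yn-1-yl)benzoate | COC(=O)c1ccc(C#CC(C)(C)O)c(O)c1 | intermediate
8 | methyl 3-hydroxy-4-[(1Z)-3-hydroxy-3-methylbut-1-en-1-yl]benzoate | COC(=O)c1ccc(/C=C\C(C)(C)O)c(O)c1 | intermediate
9 | methyl 2,2-dimethyl-10-oxo-1-oxaspiro[4.5]deca-3,6,8-triene-8-carboxylate (spiro ortho-quinol ether, racemic, not isolated) | COC(=O)C1=CC(=O)C2(C=C1)OC(C)(C)C=C2 | intermediate
10 | methyl 8-hydroxy-2,2-dimethyl-2H-chromene-6-carboxylate | COC(=O)c1cc(O)c2OC(C)(C)C=Cc2c1 | intermediate
11 | 1-[2-hydroxy-4,6-bis(methoxymethoxy)-3-(3-methylbut-2-en-1-yl)phenyl]-3-(8-hydroxy-2,2-dimethyl-2H-chromen-6-yl)propane-1,3-dione | CC(C)=CCc1c(OCOC)cc(OCOC)c(C(=O)CC(=O)c2cc(O)c3OC(C)(C)C=Cc3c2)c1O | intermediate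
12 | 2-(8-hydroxy-2,2-dimethyl-2H-chromen-6-yl)-5,7-bis(methoxymethoxy)-8-(3-methylbut-2-en-1-yl)-4H-chromen-4-one (bis-MOM flavone, not isolated) | CC(C)=CCc1c(OCOC)cc(OCOC)c2c(=O)cc(-c3cc(O)c4OC(C)(C)C=Cc4c3)oc12 | intermediate
13 | 5,7-dihydroxy-2-(8-hydroxy-2,2-dimethyl-2H-chromen-6-yl)-8-(3-methylbut-2-en-1-yl)-4H-chromen-4-one | CC(C)=CCc1c(O)cc(O)c2c(=O)cc(-c3cc(O)c4c(c3)C=CC(C)(C)O4)oc12 | target

Total step count: 7. Longest linear sequence: 5 steps (steps 3, 4, 5, 6 and 7, from 5 and 6 to 13).

Steps most likely to fail

1. Step 5. The tertiary allylic alcohol may ionise in the acidic fluorinated medium and close onto the phenol oxygen before the oxidant acts. The dienone may also dimerise by Diels–Alder reaction before it rearranges, or oxygen may migrate in place of carbon. The fallback takes the double bond out of play during dearomatisation and restores it afterwards, while keeping the same ring enlargement. It sets out from 7: exhaustive hydrogenation (H2, Pd/C, EtOAc) should give methyl 3-hydroxy-4-(3-hydroxy-3-methylbutyl)benzoate F1. PhI(OAc)2 should turn this into the saturated spiro ether methyl 2,2-dimethyl-10-oxo-1-oxaspiro[4.5]deca-6,8-diene-8-carboxylate F2, which has no allylic C–O bond to ionise. BF3·OEt2 should rearrange F2 with alkyl shift to methyl 8-hydroxy-2,2-dimethyl-3,4-dihydro-2H-chromene-6-carboxylate F3, and DDQ in hot dioxane should dehydrogenate F3 across C3–C4. The path comes back to the route at 10.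

2. Step 7. The MOM group next to the ketone may be lost before the pyranone has closed, so that closure through the newly freed oxygen would give the 6-prenyl isomer. At the deprotection stage the freed 7-hydroxyl may also add across the prenyl double bond under protic acid. The fallback separates the two events and takes protic acid out of the deprotection. It sets out from 11: PPTS in toluene at 80 °C over 4 Å sieves, with no nucleophile to accept the MOM groups, should close the ring so that 12 can be isolated. ZnBr2 with n-PrSH in CH2Cl2 at 0 °C should then pass the MOM groups to sulfur within minutes. The path comes back to the route at 13 and makes no compound outside the list (entry F0).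

3. Step 6. Addition of the enolate to an ester that is deactivated by its own phenolate may be slow, leading to recovery of both partners or retro-Claisen cleavage on forcing. The fallback delivers the acyl group intramolecularly by a Baker–Venkataraman rearrangement. It sets out from 10: MOMCl and i-Pr2NEt should give methyl 8-(methoxymethoxy)-2,2-dimethyl-2H-chromene-6-carboxylate F4, and LiOH in aqueous THF should give 8-(methoxymethoxy)-2,2-dimethyl-2H-chromene-6-carboxylic acid F5. EDC and DMAP with phenol 4 should give the aryl ester 2-acetyl-3,5-bis(methoxymethoxy)-6-(3-methylbut-2-en-1-yl)phenyl 8-(methoxymethoxy)-2,2-dimethyl-2H-chromene-6-carboxylate F6. KOH in pyridine should then shift the acyl group from oxygen to the enolate carbon to give 1-[2-hydroxy-4,6-bis(methoxymethoxy)-3-(3-methylbut-2-en-1-yl)phenyl]-3-[8-(methoxymethoxy)-2,2-dimethyl-2H-chromen-6-yl]propane-1,3-dione F7. The conditions of step 7 should close the ring and remove all three MOM groups, so the path comes back to the route at 13.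

Further compounds
F1 | step 5 | methyl 3-hydroxy-4-(3-hydroxy-3-methylbutyl)benzoate | COC(=O)c1ccc(CCC(C)(C)O)c(O)c1
F2 | step 5 | methyl 2,2-dimethyl-10-oxo-1-oxaspiro[4.5]deca-6,8-diene-8-carboxylate | COC(=O)C1=CC(=O)C2(C=C1)CCC(C)(C)O2
F3 | step 5 | methyl 8-hydroxy-2,2-dimethyl-3,4-dihydro-2H-chromene-6-carboxylate | COC(=O)c1cc(O)c2OC(C)(C)CCc2c1
F0 | step 7 | none | none
F4 | step 6 | methyl 8-(methoxymethoxy)-2,2-dimethyl-2H-chromene-6-carboxylate | COCOc1cc(C(=O)OC)cc2C=CC(C)(C)Oc12
F5 | step 6 | 8-(methoxymethoxy)-2,2-dimethyl-2H-chromene-6-carboxylic acid | COCOc1cc(C(O)=O)cc2C=CC(C)(C)Oc12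
F6 | step 6 | 2-acetyl-3,5-bis(methoxymethoxy)-6-(3-methylbut-2-en-1-yl)phenyl 8-(methoxymethoxy)-2,2-dimethyl-2H-chromene-6-carboxylate | CC(=O)c1c(OCOC)cc(OCOC)c(CC=C(C)C)c1OC(=O)c1cc(OCOC)c2OC(C)(C)C=Cc2c1
F7 | step 6 | 1-[2-hydroxy-4,6-bis(methoxymethoxy)-3-(3-methylbut-2-en-1-yl)phenyl]-3-[8-(methoxymethoxy)-2,2-dimethyl-2H-chromen-6-yl]propane-1,3-dione | CC(C)=CCc1c(OCOC)cc(OCOC)c(C(=O)CC(=O)c2cc(OCOC)c3OC(C)(C)C=Cc3c2)c1O
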